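**Retrosynthetic overview**
- Last step: global removal of three diethylcarbamates from a tris-carbamate isoflav-3-ene. Rings A and B are bought; ring C is the only ring made, and it is made last.
- Key disconnection: ring C is cut at C4–C4a and O1–C8a (and at O1–C2), which leads back to an aryne of ring A (C4a≡C8a) and a 2-arylacrolein that carries ring B and C2–C3–C4.
- Enabling feature: the C5 methoxy group of ring A sits ortho to C4a and polarises the aryne, so the aldehyde oxygen bonds to C8a and the carbonyl carbon to C4a. C2 is an unsubstituted CH2 and C3=C4 is at the 2H-chromene level, exactly what CH2=C(Ar)–CHO delivers after oxa-6π closure; the target has no stereocentre.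
- Aryne precursor (a 2-silylaryl triflate) from 5-bromovanillin: Dakin oxidation; the bromine marks C8a and is exchanged for SiMe3 by a retro-Brook shift; the prenyl group enters at C6 by carbamate/methoxy-directed metalation.
- Enal from 2,4-dihydroxyacetophenone: carbamoylation, Wittig methylenation, allylic oxidation with SeO2.

Key step: step 10

**Step 1**
Reactants: 1 5-bromovanillin (3-bromo-4-hydroxy-5-methoxybenzaldehyde)
Product: 3 2-bromo-6-methoxybenzene-1,4-diol, via aryl formate 2 (not isolated)
Conditions: H2O2 (30% aq.), NaOH (aq.), 0 °C → rt, argon; then Na2S2O4, HCl to pH 3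
Reagents that add atoms: hydrogen peroxide, OO
Why: Dakin oxidation, in which the para-hydroxy group drives aryl migration in the peroxide adduct and formate 2 is saponified in situ; the bromine ortho to the original phenol marks the carbon that becomes C8a.

**Step 2**
Reactants: 3 2-bromo-6-methoxybenzene-1,4-diol
Product: 7 3-methoxy-4-(methoxymethoxy)-5-(trimethylsilyl)phenol, via bis(trimethylsilyl) ether 4 (not isolated), via lithium phenoxide 5 (not isolated), via O-silyl MOM ether 6 (not isolated)
Conditions: HMDS, 80 °C, then evaporation; n-BuLi, THF, −78 → −20 °C; MOMCl, DMPU, −78 °C → rt; K2CO3 (cat.), MeOH, rt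
Reagents that add atoms: hexamethyldisilazane, C[Si](C)(C)N[Si](C)(C)C; chloromethyl methyl ether, COCCl
Why: Retro-Brook (1,3 O→C silyl) rearrangement as used for 2-silylaryl triflate synthesis: Br–Li exchange at −78 °C outruns attack at silicon, the silyl group of the flanking oxygen moves to carbon and frees only that oxygen as hindered phenoxide 5, which MOMCl caps, while the distal OSiMe3 (sterically preferred on the unhindered oxygen) is removed by methanolysis, so the two hydroquinone oxygens are told apart without a selective protection.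

**Step 3**
Reactants: 7 3-methoxy-4-(methoxymethoxy)-5-(trimethylsilyl)phenol
Product: 8 3-methoxy-4-(methoxymethoxy)-5-(trimethylsilyl)phenyl diethylcarbamate
Conditions: ClCONEt2, K2CO3, MeCN, reflux
Reagents that add atoms: diethylcarbamoyl chloride, CCN(CC)C(Cl)=O
Why: Standard O-carbamoylation of the only free phenol, which installs the group that directs the next metalation and protects the C7 oxygen to the end.

**Step 4**
Reactants: 8 3-methoxy-4-(methoxymethoxy)-5-(trimethylsilyl)phenyl diethylcarbamate
Product: 11 3-methoxy-4-(methoxymethoxy)-2-(3-methylbut-2-en-1-yl)-5-(trimethylsilyl)phenyl diethylcarbamate, via aryllithium 9 (not isolated), via arylcopper 10 (not isolated)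
Conditions: s-BuLi, TMEDA, THF, −78 °C; CuBr·SMe2, −78 °C; prenyl bromide, −78 → 0 °C
Reagents that add atoms: prenyl bromide (1-bromo-3-methylbut-2-ene), CC(C)=CCBr
Why: Directed ortho-metalation at the only cooperative site, between OCONEt2 and OMe (the other carbamate-ortho position is shielded by SiMe3 and both flanks of OMOM are substituted), followed by transmetalation to copper at −78 °C, which suppresses the anionic Fries shift and should give SN2 coupling with prenyl bromide.

**Step 5**
Reactants: 11 3-methoxy-4-(methoxymethoxy)-2-(3-methylbut-2-en-1-yl)-5-(trimethylsilyl)phenyl diethylcarbamate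
Product: 12 4-hydroxy-3-methoxy-2-(3-methylbut-2-en-1-yl)-5-(trimethylsilyl)phenyl diethylcarbamate
Conditions: camphorsulfonic acid (cat.), MeOH, 40 °C
Reagents that add atoms: none
Why: Acid-catalysed transacetalisation of the aryl MOM ether to dimethoxymethane, under conditions too mild for protodesilylation or for addition to the prenyl alkene; the carbamate is inert and no free phenol flanks the prenyl group.

**Step 6**
Reactants: 12 4-hydroxy-3-methoxy-2-(3-methylbut-2-en-1-yl)-5-(trimethylsilyl)phenyl diethylcarbamate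
Product: 13 4-(diethylcarbamoyloxy)-2-methoxy-3-(3-methylbut-2-en-1-yl)-6-(trimethylsilyl)phenyl trifluoromethanesulfonate
Conditions: Tf2O, pyridine, CH2Cl2, 0 °C
Reagents that add atoms: trifluoromethanesulfonic anhydride, O=S(=O)(OS(=O)(=O)C(F)(F)F)C(F)(F)F
Why: O-triflation of a 2-silylphenol, the standard last step to a fluoride-triggered aryne precursor.

**Step 7**
Reactants: 14 2,4-dihydroxyacetophenone
Product: 15 4-acetyl-1,3-phenylene bis(diethylcarbamate)
Conditions: ClCONEt2 (2.5 equiv), K2CO3, MeCN, reflux
Reagents that add atoms: diethylcarbamoyl chloride, CCN(CC)C(Cl)=O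
Why: Double O-carbamoylation with a weak base, which avoids ketone enolate formation and hence the carbamoyl Baker–Venkataraman shift; the chelated ortho-hydroxyl reacts at reflux.

**Step 8**
Reactants: 15 4-acetyl-1,3-phenylene bis(diethylcarbamate)
Product: 16 4-(prop-1-en-2-yl)-1,3-phenylene bis(diethylcarbamate)
Conditions: MePPh3Br (1.3 equiv), KOtBu (1.2 equiv), THF, 0 °C → rt
Reagents that add atoms: methyltriphenylphosphonium bromide (ylide formed in the flask), C[P+](c1ccccc1)(c1ccccc1)c1ccccc1.[Br-]
Why: Wittig methylenation, in which addition of the unhindered ylide to the methyl ketone at 0 °C should be faster than enolisation and the diethylcarbamates are inert to the ylide.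

**Step 9**
Reactants: 16 4-(prop-1-en-2-yl)-1,3-phenylene bis(diethylcarbamate)
Product: 17 4-(3-oxoprop-1-en-2-yl)-1,3-phenylene bis(diethylcarbamate)
Conditions: SeO2, 1,4-dioxane, H2O (trace), 90 °C; used at once
Reagents that add atoms: selenium dioxide, O=[Se]=O
Why: Riley allylic oxidation (ene reaction, then [2,3]-shift) of the only allylic C–H bonds, the established route from α-methylstyrenes to 2-arylacroleins; 17 is used fresh because such enals dimerise.

**Step 10**
Reactants: 13 4-(diethylcarbamoyloxy)-2-methoxy-3-(3-methylbut-2-en-1-yl)-6-(trimethylsilyl)phenyl trifluoromethanesulfonate; 17 4-(3-oxoprop-1-en-2-yl)-1,3-phenylene bis(diethylcarbamate)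
Product: 21 3-[2,4-bis(diethylcarbamoyloxy)phenyl]-5-methoxy-6-(3-methylbut-2-en-1-yl)-2H-chromen-7-yl diethylcarbamate, via aryne 18 (not isolated), via benzoxete 19 (not isolated), via o-quinone methide 20 (not isolated)
Conditions: CsF (3 equiv), MeCN/toluene (1:1), rt → 45 °C, slow addition of 13 to 17 (2.5 equiv)
Reagents that add atoms: none
Why: Fluoride removes SiMe3 from 13 with loss of triflate to give aryne 18 (C4a≡C8a); the aldehyde oxygen of 17 adds to C8a and the aryl anion developing at C4a closes on the carbonyl carbon (stepwise formal [2+2]) to benzoxete 19, whose thermal 4π ring opening gives o-quinone methide 20, which closes through O1–C2 to the 2H-chromene. The closest known reaction type is the annulation of fluoride-generated arynes with α,β-unsaturated aldehydes to 2H-chromenes, together with the analogous aryne/formamide C=O insertion. Ring closures: the transient four-membered oxete by 4-exo collapse of the zwitterion onto the oxocarbenium carbon, and ring C by thermal disrotatory oxa-6π electrocyclisation of the 1-oxatriene O=C8a–C4a=C4–C3=C2. No stereocentre is formed, since the benzoxete carbon returns to sp2 and C2 is CH2. The step needs regioselectivity, and the C5 methoxy group secures it: being ortho to C4a it distorts and polarises the aryne so that oxygen attacks the remote, unhindered C8a and the carbanion sits next to the inductively withdrawing oxygen; the same group disfavours the E quinone methide by A(1,3) strain, and any E isomer can return through 19. Chemoselectivity (aldehyde C=O over carbamate C=O, ene and [4+2] paths) rests on excess 17, the absence of allylic C–H in 17, slow generation of 18, and the prenyl group being out of reach of the aryne carbons.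

**Step 11**
Reactants: 21 3-[2,4-bis(diethylcarbamoyloxy)phenyl]-5-methoxy-6-(3-methylbut-2-en-1-yl)-2H-chromen-7-yl diethylcarbamate
Product: 22 dehydroglyasperin C, 4-[7-hydroxy-5-methoxy-6-(3-methylbut-2-en-1-yl)-2H-chromen-3-yl]benzene-1,3-diol
Conditions: LiAlH4 (excess), THF, 0 → 45 °C, argon; then degassed aq. potassium sodium tartrate, pH 6
Reagents that add atoms: none
Why: Hydride reduction of aryl N,N-diethylcarbamates releases the three phenoxides under non-acidic conditions (each carbonyl leaves as N,N-diethylmethylamine), which avoids acid-induced pterocarpan formation from the 2'-hydroxy isoflav-3-ene and cyclisation of the prenyl group onto the C7 phenol; the chromene and prenyl alkenes are inert to LiAlH4.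

**Compound list**
1 | 5-bromovanillin (3-bromo-4-hydroxy-5-methoxybenzaldehyde) | COc1cc(C=O)cc(Br)c1O | starting material
2 | 3-bromo-4-hydroxy-5-methoxyphenyl formate | COc1cc(OC=O)cc(Br)c1O | intermediate
3 | 2-bromo-6-methoxybenzene-1,4-diol | COc1cc(O)cc(Br)c1O | intermediate
4 | 2-bromo-6-methoxy-1,4-bis(trimethylsilyloxy)benzene | COc1cc(O[Si](C)(C)C)cc(Br)c1O[Si](C)(C)C | intermediate
5 | lithium 2-methoxy-6-(trimethylsilyl)-4-(trimethylsilyloxy)phenolate | [Li+].[O-]c1c(OC)cc(O[Si](C)(C)C)cc1[Si](C)(C)C | intermediate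
6 | 1-methoxy-2-(methoxymethoxy)-3-(trimethylsilyl)-5-(trimethylsilyloxy)benzene | COCOc1c(OC)cc(O[Si](C)(C)C)cc1[Si](C)(C)C | intermediate
7 | 3-methoxy-4-(methoxymethoxy)-5-(trimethylsilyl)phenol | COCOc1c(OC)cc(O)cc1[Si](C)(C)C | intermediate
8 | 3-methoxy-4-(methoxymethoxy)-5-(trimethylsilyl)phenyl diethylcarbamate | COCOc1c(OC)cc(OC(=O)N(CC)CC)cc1[Si](C)(C)C | intermediate
9 | [6-(diethylcarbamoyloxy)-2-methoxy-3-(methoxymethoxy)-4-(trimethylsilyl)phenyl]lithium | COCOc1c(OC)c([Li])c(OC(=O)N(CC)CC)cc1[Si](C)(C)C | intermediate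
10 | [6-(diethylcarbamoyloxy)-2-methoxy-3-(methoxymethoxy)-4-(trimethylsilyl)phenyl]copper | COCOc1c(OC)c([Cu])c(OC(=O)N(CC)CC)cc1[Si](C)(C)C | intermediate
11 | 3-methoxy-4-(methoxymethoxy)-2-(3-methylbut-2-en-1-yl)-5-(trimethylsilyl)phenyl diethylcarbamate | COCOc1c(OC)c(CC=C(C)C)c(OC(=O)N(CC)CC)cc1[Si](C)(C)C | intermediate
12 | 4-hydroxy-3-methoxy-2-(3-methylbut-2-en-1-yl)-5-(trimethylsilyl)phenyl diethylcarbamate | COc1c(O)c([Si](C)(C)C)cc(OC(=O)N(CC)CC)c1CC=C(C)C | intermediate
13 | 4-(diethylcarbamoyloxy)-2-methoxy-3-(3-methylbut-2-en-1-yl)-6-(trimethylsilyl)phenyl trifluoromethanesulfonate | COc1c(OS(=O)(=O)C(F)(F)F)c([Si](C)(C)C)cc(OC(=O)N(CC)CC)c1CC=C(C)C | intermediate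
14 | 2,4-dihydroxyacetophenone | CC(=O)c1ccc(O)cc1O | starting material
15 | 4-acetyl-1,3-phenylene bis(diethylcarbamate) | CC(=O)c1ccc(OC(=O)N(CC)CC)cc1OC(=O)N(CC)CC | intermediate
16 | 4-(prop-1-en-2-yl)-1,3-phenylene bis(diethylcarbamate) | CC(=C)c1ccc(OC(=O)N(CC)CC)cc1OC(=O)N(CC)CC | intermediate
17 | 4-(3-oxoprop-1-en-2-yl)-1,3-phenylene bis(diethylcarbamate) | C=C(C=O)c1ccc(OC(=O)N(CC)CC)cc1OC(=O)N(CC)CC | intermediate
18 | 5-(diethylcarbamoyloxy)-3-methoxy-4-(3-methylbut-2-en-1-yl)benzyne (1,2-didehydrobenzene) | COC1=C(CC=C(C)C)C(OC(=O)N(CC)CC)=CC#C1 | intermediate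
19 | 2-{1-[2,4-bis(diethylcarbamoyloxy)phenyl]ethenyl}-3-methoxy-4-(3-methylbut-2-en-1-yl)-2H-benzo[b]oxet-5-yl diethylcarbamate (racemic) | COc1c2C(C(=C)c3ccc(OC(=O)N(CC)CC)cc3OC(=O)N(CC)CC)Oc2cc(OC(=O)N(CC)CC)c1CC=C(C)C | intermediate
20 | (Z)-o-quinone methide: 6-{2-[2,4-bis(diethylcarbamoyloxy)phenyl]prop-2-en-1-ylidene}-3-(diethylcarbamoyloxy)-5-methoxy-4-(3-methylbut-2-en-1-yl)cyclohexa-2,4-dien-1-one | C=C(c1ccc(OC(=O)N(CC)CC)cc1OC(=O)N(CC)CC)/C=C1\C(=O)C=C(OC(=O)N(CC)CC)C(CC=C(C)C)=C1OC | intermediate
21 | 3-[2,4-bis(diethylcarbamoyloxy)phenyl]-5-methoxy-6-(3-methylbut-2-en-1-yl)-2H-chromen-7-yl diethylcarbamate | COc1c2c(cc(OC(=O)N(CC)CC)c1CC=C(C)C)OCC(c1ccc(OC(=O)N(CC)CC)cc1OC(=O)N(CC)CC)=C2 | intermediate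
22 | dehydroglyasperin C, 4-[7-hydroxy-5-methoxy-6-(3-methylbut-2-en-1-yl)-2H-chromen-3-yl]benzene-1,3-diol | COc1c2c(cc(O)c1CC=C(C)C)OCC(c1ccc(O)cc1O)=C2 | target

**Step count and risks**
Total step count: 11. Longest linear sequence: 8 steps (steps 1–6, 10, 11).

Steps most likely to fail:

Step 10. The aryne may be consumed by other partners: [4+2] addition to the styrene unit of 17, addition to carbamate carbonyl oxygens, or an intermolecular ene reaction with a prenyl group. Fluoride may also oligomerise the enal before it meets the aryne. The fallback sets out from 13 and 15 and returns at 21. Aryne 18 is generated from 13 in DMF (CsF, DMF, rt, aqueous work-up); formamide C=O insertion with the same regiochemistry and hydrolysis should give the salicylaldehyde 4-formyl-5-hydroxy-3-methoxy-2-(3-methylbut-2-en-1-yl)phenyl diethylcarbamate F1. Ketone 15 is α-brominated (CuBr2, EtOAc/CHCl3, reflux) to 4-(bromoacetyl)-1,3-phenylene bis(diethylcarbamate) F2. O-Alkylation of F1 by F2 (K2CO3, acetone, rt, mild enough to avoid aldol closure to a benzofuran) should give the keto aldehyde 5-{2-[2,4-bis(diethylcarbamoyloxy)phenyl]-2-oxoethoxy}-4-formyl-3-methoxy-2-(3-methylbut-2-en-1-yl)phenyl diethylcarbamate F3. Intramolecular McMurry coupling (TiCl4, Zn, pyridine, THF, reflux, high dilution) then joins the two carbonyl carbons as C3=C4 and gives 21.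

Step 9. The oxidation may stall at the allylic alcohol or run on, and the enal may oligomerise under the hot, selenium-containing conditions. The fallback sets out from 15 and returns at 17, bypassing 16. Soft enolisation and O-triflation (Tf2O, 2,6-di-tert-butyl-4-methylpyridine, CH2Cl2, 0 °C → rt) should give the vinyl triflate 4-{1-[(trifluoromethylsulfonyl)oxy]ethenyl}-1,3-phenylene bis(diethylcarbamate) F4. Palladium-catalysed formylation (Pd(PPh3)4, CO (1 atm), Bu3SnH, THF, 50 °C) should then give 17 under neutral, non-oxidising conditions.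

Step 2. Intermolecular oxygen-to-oxygen silyl transfer between phenoxide and silyl ether before the MOM capping could scramble which oxygen is capped; incomplete silyl migration or attack of n-BuLi at silicon would also erode the one-pot sequence. The fallback sets out from 1 and returns at 8, fixing each oxygen in a separate step. MOM protection of 1 (MOMCl, i-Pr2NEt, CH2Cl2) gives 3-bromo-5-methoxy-4-(methoxymethoxy)benzaldehyde F5. Baeyer–Villiger oxidation (mCPBA, NaHCO3, CH2Cl2) gives 3-bromo-5-methoxy-4-(methoxymethoxy)phenyl formate F6, which is methanolysed (K2CO3, MeOH) to 3-bromo-5-methoxy-4-(methoxymethoxy)phenol F7. Carbamoylation (ClCONEt2, K2CO3, MeCN, reflux) gives 3-bromo-5-methoxy-4-(methoxymethoxy)phenyl diethylcarbamate F8. Br–Li exchange and C-silylation (n-BuLi, THF, −78 °C, then Me3SiCl) should give 8.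

**Further compounds**
F1 | step 10 | 4-formyl-5-hydroxy-3-methoxy-2-(3-methylbut-2-en-1-yl)phenyl diethylcarbamate | COc1c(C=O)c(O)cc(OC(=O)N(CC)CC)c1CC=C(C)C
F2 | step 10 | 4-(bromoacetyl)-1,3-phenylene bis(diethylcarbamate) | O=C(CBr)c1ccc(OC(=O)N(CC)CC)cc1OC(=O)N(CC)CC
F3 | step 10 | 5-{2-[2,4-bis(diethylcarbamoyloxy)phenyl]-2-oxoethoxy}-4-formyl-3-methoxy-2-(3-methylbut-2-en-1-yl)phenyl diethylcarbamate | COc1c(C=O)c(OCC(=O)c2ccc(OC(=O)N(CC)CC)cc2OC(=O)N(CC)CC)cc(OC(=O)N(CC)CC)c1CC=C(C)C
F4 | step 9 | 4-{1-[(trifluoromethylsulfonyl)oxy]ethenyl}-1,3-phenylene bis(diethylcarbamate) | C=C(OS(=O)(=O)C(F)(F)F)c1ccc(OC(=O)N(CC)CC)cc1OC(=O)N(CC)CC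
F5 | step 2 | 3-bromo-5-methoxy-4-(methoxymethoxy)benzaldehyde | COCOc1c(Br)cc(C=O)cc1OC
F6 | step 2 | 3-bromo-5-methoxy-4-(methoxymethoxy)phenyl formate | COCOc1c(Br)cc(OC=O)cc1OC
F7 | step 2 | 3-bromo-5-methoxy-4-(methoxymethoxy)phenol | COCOc1c(Br)cc(O)cc1OC
F8 | step 2 | 3-bromo-5-methoxy-4-(methoxymethoxy)phenyl diethylcarbamate | COCOc1c(Br)cc(OC(=O)N(CC)CC)cc1OC
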